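I began from a one-step world: free catalyst turns left-handed substrate into product at a steady pace, so the loss by a fixed time goes with the catalyst charged.

| setting | dawn | noon | spring | north | south-west |
|---|---|---|---|---|---|
| left-handed substrate | 0.20 M | 0.20 M | 0.20 M | 0.20 M | 0.20 M |
| right-handed substrate | 0.20 M | 0.20 M | 0.20 M | 0.20 M | 0.20 M |
| gas | 53 mM (held) | 53 mM (held) | 53 mM (held) | 53 mM (held) | 53 mM (held) |
| free catalyst | 1.8 mM | 2.6 mM | 4.5 mM | 3.8 mM | 2.0 mM |
| remark | run made earlier | run made earlier | run made earlier |  |  |
| time |  |  |  | 20 min | 20 min |

- dawn (time / min: right-handed substrate / %, left-handed substrate / %): 2.00: 49.8, 50.0; 5.00: 47.9, 47.7; 10.0: 51.0, 46.2; 15.0: 49.6, 44.9; 20.0: 48.6, 42.6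
- noon (time / min: right-handed substrate / %, left-handed substrate / %): 2.00: 49.5, 49.3; 5.00: 49.2, 46.8; 10.0: 49.8, 43.8; 15.0: 50.3, 40.2; 20.0: 48.2, 39.3
- spring (time / min: right-handed substrate / %, left-handed substrate / %): 4.00: 49.1, 47.6; 8.00: 48.7, 43.7; 12.0: 49.3, 40.1; 15.0: 45.6, 38.1; 20.0: 48.0, 31.6

(each reading ± 1 percentage point)

- free catalyst is single-handed; left-handed substrate and right-handed substrate are mirror images of each other, charged as a racemate, each of them at the stated concentration
- at the start none of reagent is dissolved
- what was read earlier has a scatter of 1 percentage point, one standard deviation
- reactions considered so far: free catalyst + left-handed substrate <-> catalyst intermediate A; free catalyst + right-handed substrate <-> catalyst intermediate B; reagent + catalyst intermediate A -> free catalyst + left-handed product; reagent + catalyst intermediate B -> free catalyst + right-handed product; gas <-> reagent; 2 free catalyst -> spent catalyst; reagent <-> dormant form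
- an excess is below zero if the other one leads

* the winner by excess of right-handed substrate over left-handed substrate among what is left of the two; "neither" if no more than 2 percentage points parts them (north / south-west / neither)
* excess of right-handed substrate over left-handed substrate among what is left of the two at the end, north
* excess of right-handed substrate over left-handed substrate among what is left of the two at the end, south-west

Pooled over the three runs at the last reading, the loss gave 16.4. This is the turnover count, the left-handed substrate lost by 20 min per free catalyst charged; the usual term is turnover number. Taken singly, dawn, noon and spring read 16.4, 16.5 and 16.4, each from a percentage reading with a scatter of 1 percentage point.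

North looked nearly like spring, with c(free catalyst) 3.8 mM against 4.5 mM. North held less catalyst than spring, so at the same count I reckoned its loss at 15.6% of the pair charged, against 18.4% read in spring. South-west held more catalyst than dawn, so I reckoned its loss at 8.20%, against 7.40% read at dawn.

My first round took the right-handed substrate as untouched, which gave north 18.5%. But the last readings of the three runs showed a right-handed loss too, pooled at 0.142 of the left-handed loss. I put that back and went round again. That round put north at 16.3% and south-west at 7.76%. North held twice the catalyst of south-west, and my two excesses parted by 8.5 points, more than the margin of 2 points.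

The forecast named north, with 15.3% for north and 7.6% for south-west, calling the loss “roughly proportional to catalyst”. My north stood higher than the forecast's.

The simulation gave north, with 15.7% for north and 9.22% for south-west.

    free catalyst + left-handed substrate ⇌ catalyst intermediate A (K = 6.10 M⁻¹, k = 16.0 M⁻¹ s⁻¹)
    free catalyst + right-handed substrate ⇌ catalyst intermediate B (K = 2.20 M⁻¹, k = 31.0 M⁻¹ s⁻¹)
    reagent + catalyst intermediate A → free catalyst + left-handed product (k = 4.70 M⁻¹ s⁻¹)
    reagent + catalyst intermediate B → free catalyst + right-handed product (k = 1.60 M⁻¹ s⁻¹)
    gas ⇌ reagent, rate k5*(csat - [reagent]) (kL = 0.00710 s⁻¹)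
    2 free catalyst → spent catalyst (k = 0.210 M⁻¹ s⁻¹)
    reagent ⇌ dormant form (K = 95.0, k = 0.0410 s⁻¹)

The neighbour flask was north with 9.5 × 10⁻⁴ M of free catalyst, read at the same time. The same count put its left-handed loss at 3.90%. With the same right-handed share, I reckoned its excess at 3.50%. The flask gave 4.69%, which is more than my figure. Counted as left-handed product per catalyst charged, the neighbour flask stood at 21.1 against 15.8 in north. Spent catalyst at 20.0 min stood at 6.73% of the catalyst charged in the neighbour flask against 24.4% in north.

The runs were computed with made-up constants, and the scatter is random.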